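The pitfall in these runs is to read 1.33 min as an early time: by then the target stands at 10.7% of the charge on average, against 12.2% at 3.00 min, so the ratio read there is no starting ratio.

| flask | substrate | remark | time |
|---|---|---|---|
| red | 0.070 M | run made earlier |  |
| green | 0.28 M | run made earlier |  |
| flask | 0.14 M |  | 10 min |

- red (time / min: target / %, isomer of the product A / %): 1.33: 11.0, 5.6; 3.00: 11.9, 10.5; 4.00: 11.7, 13.7; 6.00: 11.5, 19.5; 8.00: 10.9, 23.2; 10.0: 10.0, 26.5
- green (time / min: target / %, isomer of the product A / %): 1.33: 10.3, 6.7; 3.00: 12.6, 10.8; 4.00: 10.9, 14.0; 6.00: 10.5, 18.7; 8.00: 10.3, 22.5; 10.0: 9.4, 24.8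

(scatter of a reading: 0.5 percentage points)

* ratio of target to isomer of the product A at 2.5 s
* ratio of target to isomer of the product A at 10 min
* which of target and isomer of the product A there is more of at 10 min

- a reading or a percentage of target counts all its forms, free or not

The ratio of target to isomer of the product A (from here on simply isomer) at 10 min reads 0.377 in the red run and 0.379 in the green run, although the green run holds 4.00 times the charge. The flask's charge lies between the two, so the runs are pooled for it. The inverse, isomer per target as fractions of the charge, climbs from 0.577 at 1.33 min to 2.64 at 10.0 min. The slope between these two readings is the isomer drift, the rise of isomer per target in each minute, 0.238 min⁻¹. The pooled reading at 4.00 min lies on this line, while the one at 3.00 min lies somewhat below it.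

Run backwards, the line starts at 0.260 isomer per target. So for the first instants of the flask, the reckoning made here puts the ratio of target to isomer at 3.70 at 2.5 s, an extrapolation across a stretch without readings. For the middle of the flask, the line reaches one at 3.10 min, the reckoned time at which target and isomer stand level. At 10 min the line gives a ratio of 0.378, with isomer ahead.

The forecast gives 5 and 0.38 with isomer of the product A ahead, taking the early value as “the ratio is the ratio of initial rates”; its early ratio is higher than the one reckoned here. The flask gives 3.17 and 0.363, with isomer at 25.6% and target at 9.28%, and the two stand level at 3.12 min, beside the 3.10 min from the drift.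

    crystals ⇌ target, rate k1*(cs1 - [target]) while solid is left; crystals form when [target] > cs1 (solubility = 0.100 M, k = 0.520 s⁻¹)
    substrate ⇌ target (K = 0.380, k = 0.00420 s⁻¹)
    substrate ⇌ isomer of the product A (K = 2.00, k = 0.00130 s⁻¹)
    substrate ⇌ dormant form (K = 1.00, k = 0.0260 s⁻¹)
    target ⇌ isomer of the product B (K = 21.0, k = 0.00160 s⁻¹)
    target ⇌ isomer of the product A (k = 8.50 × 10⁻⁴ s⁻¹)

In the flask, dissolved target has a half-life of 1.0 min for going back to substrate, shorter than the 10 min of the run, whereas isomer has 18 min for going back to substrate, longer than the run. Between 5.00 min and 10.0 min the flask's target goes from 11.0% to 9.28% while its isomer goes from 16.4% to 25.6%.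

A neighbouring flask with 0.24 M of substrate also lies inside the charges of the two runs, so the drift of 0.238 min⁻¹ is taken over for it, and the line again gives 0.378 at 10 min. That flask gives 0.363, with isomer at 25.6%.

The earlier runs and the new flask are calculated with made-up constants; the scatter is artificial.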